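**Retrosynthetic overview**

1. Numbering: ring C1 (CH bearing the side chain), C2, C3=C4(CH3), C5, C6, C7=C8(CH2OH), C9, C10, C11=C12(CH3), C13, C14. Enabling feature: the only ring is a 14-membered carbocycle in which C10 is an unbranched CH2 and C11 the hydrogen-bearing end of the E-C11=C12 alkene, with no stereocentre or heteroatom within three bonds, so both carbons can be carried as iodides.
2. Key disconnection C10–C11: nickel-catalysed reductive cross-electrophile macrocyclisation of the open-chain diiodide 27 (two electrophilic carbons of like polarity; free tertiary alcohol; C8 ester as CH2OH precursor). The single ring is formed here, and ester reduction then gives the target.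
3. C7=C8 by E-selective Horner–Wadsworth–Emmons reaction (brings C8, C9, C10 and the CH2OH carbon); C11=C12 by zirconium-catalysed methylalumination/iodination of a terminal alkyne.
4. C2–C3 by Negishi C(sp3)–C(sp2) coupling with a (Z)-alkenyl iodide made by carbocupration of propyne (sets C3=C4).
5. Both stereocentres from nerol: Sharpless epoxidation (carbinol carbon), then copper-catalysed anti opening of the epoxide at C2 by a butynyl Grignard reagent (C1).

Key step: step 14

Assumption: nerol of high Z purity and the building blocks 3, 8, 9, 20 and 21 are taken as commercial; the target is read as R at C1, R at the carbinol carbon, with 3Z,7E,11E ring alkenes.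

**Route**

Step 1
Reactants: 1 nerol
Product: 2 [(2S,3R)-3-methyl-3-(4-methylpent-3-en-1-yl)oxiran-2-yl]methanol
Conditions: Ti(OiPr)4 (10 mol%), diethyl L-(+)-tartrate (12 mol%), tBuOOH, 4 Å MS, CH2Cl2, −20 °C
Reagents that add atoms: tert-butyl hydroperoxide, CC(C)(C)OO
Why: Sharpless asymmetric epoxidation: the allylic hydroxyl binds the titanium tartrate so that only the C2=C3 alkene reacts, and the L-(+)-tartrate delivers oxygen to the face that gives the (2S,3R)-epoxide, which fixes the configuration of the future tertiary carbinol carbon.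

Step 2
Reactants: 2 [(2S,3R)-3-methyl-3-(4-methylpent-3-en-1-yl)oxiran-2-yl]methanol; 3 (4-bromobut-1-yn-1-yl)trimethylsilane
Product: 5 (2R,3R)-3,7-dimethyl-2-[4-(trimethylsilyl)but-3-yn-1-yl]oct-6-ene-1,3-diol, via silylbutynylmagnesium bromide 4 (not isolated)
Conditions: 3, Mg, THF, 40 °C; then CuI (10 mol%), 2 (0.3 equiv relative to 4), THF, −30 to 0 °C; aq. NH4Cl
Reagents that add atoms: none
Why: Copper-catalysed Grignard opening of a 3,3-disubstituted 2,3-epoxy alcohol: the organocopper species attacks the less substituted C2 from the side opposite the C–O bond (SN2, inversion), which sets ring stereocentre C1 as R next to the retained R carbinol and gives the 1,3-diol.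

Step 3
Reactants: 5 (2R,3R)-3,7-dimethyl-2-[4-(trimethylsilyl)but-3-yn-1-yl]oct-6-ene-1,3-diol
Product: 6 (5S,6R)-5-(iodomethyl)-6,10-dimethyl-1-(trimethylsilyl)undec-9-en-1-yn-6-ol
Conditions: PPh3, I2, imidazole (premixed), CH2Cl2, 0 °C
Reagents that add atoms: iodine, II
Why: Appel reaction: only the unhindered primary hydroxyl forms the alkoxyphosphonium ion and is displaced by iodide, the tertiary alcohol being inert at 0 °C.

Step 4
Reactants: 6 (5S,6R)-5-(iodomethyl)-6,10-dimethyl-1-(trimethylsilyl)undec-9-en-1-yn-6-ol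
Product: 7 {[(5S,6R)-5-(iodomethyl)-6,10-dimethyl-1-(trimethylsilyl)undec-9-en-1-yn-6-yl]oxy}trimethylsilane
Conditions: Me3SiOTf, 2,6-lutidine, CH2Cl2, −78 °C
Reagents that add atoms: trimethylsilyl trifluoromethanesulfonate, C[Si](C)(C)OS(=O)(=O)C(F)(F)F
Why: Silylation with a silyl triflate and a hindered pyridine base caps the tertiary alcohol so that it cannot protonate the organozinc reagent of step 6, and no stereocentre is touched.

Step 5
Reactants: 8 (3-bromopropoxy)(tert-butyl)dimethylsilane; 9 propyne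
Product: 13 tert-butyl{[(4Z)-5-iodo-4-methylpent-4-en-1-yl]oxy}dimethylsilane, via silyloxypropylmagnesium bromide 10 (not isolated), via silyloxypropylcopper 11 (not isolated), via Z-alkenylcopper 12 (not isolated)
Conditions: 8, Mg, Et2O, reflux; CuBr·SMe2 (1 equiv), Et2O/Me2S, −45 °C; 9, −25 °C; I2, THF, −50 to 0 °C
Reagents that add atoms: iodine, II
Why: Carbocupration of a terminal alkyne: the alkylcopper adds syn across propyne with copper on the terminal carbon, and iodinolysis with retention gives the (Z)-2-methylalk-1-enyl iodide that carries the C3=C4 geometry.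

Step 6
Reactants: 7 {[(5S,6R)-5-(iodomethyl)-6,10-dimethyl-1-(trimethylsilyl)undec-9-en-1-yn-6-yl]oxy}trimethylsilane; 13 tert-butyl{[(4Z)-5-iodo-4-methylpent-4-en-1-yl]oxy}dimethylsilane
Product: 15 tert-butyl{[(4Z,7R,8R)-4,8,12-trimethyl-7-[4-(trimethylsilyl)but-3-yn-1-yl]-8-(trimethylsilyloxy)trideca-4,11-dien-1-yl]oxy}dimethylsilane, via alkylzinc iodide 14 (not isolated)
Conditions: 7, Zn dust, LiCl, THF, 40 °C; then 13, Pd(PPh3)4 (5 mol%), THF, 50 °C
Reagents that add atoms: none
Why: Negishi coupling: zinc inserts into the primary C–I bond and palladium-catalysed C(sp3)–C(sp2) coupling with the alkenyl iodide proceeds with retention of the Z geometry, the stereocentres being remote from the zinc-bearing carbon and unaffected.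

Step 7
Reactants: 15 tert-butyl{[(4Z,7R,8R)-4,8,12-trimethyl-7-[4-(trimethylsilyl)but-3-yn-1-yl]-8-(trimethylsilyloxy)trideca-4,11-dien-1-yl]oxy}dimethylsilane
Product: 16 (4Z,7R)-7-[(2R)-2-hydroxy-6-methylhept-5-en-2-yl]-4-methylundec-4-en-10-yn-1-ol
Conditions: Bu4NF (4 equiv), THF, 0 °C to rt
Reagents that add atoms: none
Why: Fluoride-mediated desilylation cleaves the alkynyl C–Si bond and both silyl ethers in one operation, freeing the terminal alkyne for carbometalation and the primary alcohol for oxidation.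

Step 8
Reactants: 16 (4Z,7R)-7-[(2R)-2-hydroxy-6-methylhept-5-en-2-yl]-4-methylundec-4-en-10-yn-1-ol
Product: 18 (4Z,7R,10E)-7-[(2R)-2-hydroxy-6-methylhept-5-en-2-yl]-11-iodo-4,10-dimethylundeca-4,10-dien-1-ol, via E-alkenyldimethylalane 17 (not isolated)
Conditions: Me3Al (5 equiv), Cp2ZrCl2 (50 mol%), CH2Cl2, 0 °C to rt; then I2 (1.1 equiv), THF, −78 to −30 °C
Reagents that add atoms: trimethylaluminium, C[Al](C)C; iodine, II
Why: Zirconium-catalysed methylalumination (Negishi carboalumination) adds methyl and aluminium syn with aluminium on the terminal carbon while the hydroxyls are masked in situ as aluminium alkoxides, and iodinolysis with retention sets the E geometry of C11=C12; the mixture is kept at or below room temperature so that no chelation-driven isomerisation of the alkenylalane occurs.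

Step 9
Reactants: 18 (4Z,7R,10E)-7-[(2R)-2-hydroxy-6-methylhept-5-en-2-yl]-11-iodo-4,10-dimethylundeca-4,10-dien-1-ol
Product: 19 (4Z,7R,10E)-7-[(2R)-2-hydroxy-6-methylhept-5-en-2-yl]-11-iodo-4,10-dimethylundeca-4,10-dienal
Conditions: TEMPO (10 mol%), PhI(OAc)2, CH2Cl2, rt
Reagents that add atoms: none
Why: Oxoammonium (TEMPO) oxidation with PhI(OAc)2 as terminal oxidant converts only the primary alcohol into the aldehyde and leaves the tertiary alcohol, the alkenyl iodide and the alkenes untouched.

Step 10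
Reactants: 20 tert-butyl 2-(diethoxyphosphoryl)acetate; 21 (2-bromoethoxy)(tert-butyl)dimethylsilane
Product: 23 tert-butyl 4-[(tert-butyldimethylsilyl)oxy]-2-(diethoxyphosphoryl)butanoate (racemic), via sodium phosphonoacetate carbanion 22 (not isolated)
Conditions: NaH, DMF, 0 °C; then 21, NaI (cat.), 60 °C
Reagents that add atoms: none
Why: C-Alkylation of a stabilised phosphonate carbanion (SN2 at the primary bromide) installs the two-carbon arm that becomes C9 and C10, and the new stereocentre is of no consequence because it becomes sp2 in step 11.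

Step 11
Reactants: 19 (4Z,7R,10E)-7-[(2R)-2-hydroxy-6-methylhept-5-en-2-yl]-11-iodo-4,10-dimethylundeca-4,10-dienal; 23 tert-butyl 4-[(tert-butyldimethylsilyl)oxy]-2-(diethoxyphosphoryl)butanoate
Product: 25 tert-butyl (2E,6Z,9R,12E)-2-{2-[(tert-butyldimethylsilyl)oxy]ethyl}-9-[(2R)-2-hydroxy-6-methylhept-5-en-2-yl]-13-iodo-6,12-dimethyltrideca-2,6,12-trienoate, via bromomagnesium phosphonate carbanion 24 (not isolated)
Conditions: 23 (2.2 equiv), MeMgBr (2.0 equiv), THF, 0 °C to rt; then 19, reflux
Reagents that add atoms: none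
Why: Horner–Wadsworth–Emmons olefination: the magnesium-chelated α-branched phosphonate adds reversibly and eliminates through the less hindered oxaphosphetane, which places the ester trans to the C6 chain (E) and so sets the C7=C8 geometry, while the phosphonate anion is too weak a base to disturb the tertiary alcohol.

Step 12
Reactants: 25 tert-butyl (2E,6Z,9R,12E)-2-{2-[(tert-butyldimethylsilyl)oxy]ethyl}-9-[(2R)-2-hydroxy-6-methylhept-5-en-2-yl]-13-iodo-6,12-dimethyltrideca-2,6,12-trienoate
Product: 26 tert-butyl (2E,6Z,9R,12E)-2-(2-hydroxyethyl)-9-[(2R)-2-hydroxy-6-methylhept-5-en-2-yl]-13-iodo-6,12-dimethyltrideca-2,6,12-trienoate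
Conditions: HF·pyridine, pyridine, THF, 0 °C
Reagents that add atoms: none
Why: Fluoride cleaves the primary silyl ether under mildly acidic conditions, and the bulky tert-butyl ester keeps the liberated γ-hydroxyl from lactonising.

Step 13
Reactants: 26 tert-butyl (2E,6Z,9R,12E)-2-(2-hydroxyethyl)-9-[(2R)-2-hydroxy-6-methylhept-5-en-2-yl]-13-iodo-6,12-dimethyltrideca-2,6,12-trienoate
Product: 27 tert-butyl (2E,6Z,9R,12E)-9-[(2R)-2-hydroxy-6-methylhept-5-en-2-yl]-13-iodo-2-(2-iodoethyl)-6,12-dimethyltrideca-2,6,12-trienoate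
Conditions: PPh3, I2, imidazole (premixed), CH2Cl2, 0 °C
Reagents that add atoms: iodine, II
Why: Appel reaction: the primary alcohol is converted into the iodide by SN2 displacement of its alkoxyphosphonium ion, the tertiary alcohol and the alkenyl iodide being inert.

Step 14
Reactants: 27 tert-butyl (2E,6Z,9R,12E)-9-[(2R)-2-hydroxy-6-methylhept-5-en-2-yl]-13-iodo-2-(2-iodoethyl)-6,12-dimethyltrideca-2,6,12-trienoate
Product: 28 tert-butyl (1E,5Z,8R,11E)-8-[(2R)-2-hydroxy-6-methylhept-5-en-2-yl]-5,11-dimethylcyclotetradeca-1,5,11-triene-1-carboxylate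
Conditions: NiI2 (30 mol%), 4,4'-di-tert-butyl-2,2'-bipyridine (30 mol%), Mn powder (4 equiv), NaI (0.5 equiv), DMA, 40 °C; 27 added by syringe pump over 12 h (final 2 mM)
Reagents that add atoms: none
Why: Zerovalent nickel, formed from NiI2 and the bipyridine by Mn, inserts into the alkenyl C11–I bond, while the primary C10–I bond is turned by halogen-atom abstraction at a monovalent nickel centre into the C10 radical, which is captured at the alkenylnickel centre and leaves by C(sp3)–C(sp2) reductive elimination from trivalent nickel, so two electrophilic carbons of like polarity are joined with Mn as terminal reductant. The closest known reaction type is the nickel-catalysed reductive cross-electrophile coupling of alkenyl halides with primary alkyl halides, which retains alkene geometry and tolerates free alcohols and esters. The single ring, the 14-membered carbocycle, is closed end to end as a macrocyclisation of an α,ω-dielectrophile by radical capture at the metal, not by exo or endo radical addition to an alkene. No stereocentre is formed: the E geometry of C11=C12 is carried over from the alkenyl iodide with retention, and C1 and the carbinol carbon lie four or more bonds away and are untouched. The step needs intramolecular cross-coupling to win over oligomerisation, homocoupling and hydrodehalogenation: the different activation modes of the two C–I bonds give the cross-selectivity, slow addition at high dilution favours ring closure, and the one Z and two E trisubstituted alkenes remove rotors from the chain so that its ends can meet. Any reversible 3-exo attack of the homoallylic C10 radical on C8 is degenerate (C9 and C10 are both CH2) and reopens to the more stable E-enoate, which is why the ring is closed at the ester stage.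

Step 15
Reactants: 28 tert-butyl (1E,5Z,8R,11E)-8-[(2R)-2-hydroxy-6-methylhept-5-en-2-yl]-5,11-dimethylcyclotetradeca-1,5,11-triene-1-carboxylate
Product: 29 (2R)-2-[(1R,3Z,7E,11E)-8-(hydroxymethyl)-4,12-dimethylcyclotetradeca-3,7,11-trien-1-yl]-6-methylhept-5-en-2-ol
Conditions: iBu2AlH (5 equiv), CH2Cl2, −78 to 0 °C; aq. Rochelle salt
Reagents that add atoms: none
Why: Hydride 1,2-reduction of the α,β-unsaturated ester with iBu2AlH gives the allylic alcohol without conjugate reduction or change of alkene geometry, and no protecting group remains to be removed.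

**Compound list**

1 | nerol, (2Z)-3,7-dimethylocta-2,6-dien-1-ol | CC(C)=CCC/C(C)=C\CO | starting material
2 | [(2S,3R)-3-methyl-3-(4-methylpent-3-en-1-yl)oxiran-2-yl]methanol | OC[C@@H]1O[C@]1(C)CCC=C(C)C | intermediate
3 | (4-bromobut-1-yn-1-yl)trimethylsilane | C[Si](C)(C)C#CCCBr | starting material
4 | [4-(trimethylsilyl)but-3-yn-1-yl]magnesium bromide | C[Si](C)(C)C#CCC[Mg]Br | intermediate (not isolated)
5 | (2R,3R)-3,7-dimethyl-2-[4-(trimethylsilyl)but-3-yn-1-yl]oct-6-ene-1,3-diol | CC(C)=CCC[C@@](C)(O)[C@H](CCC#C[Si](C)(C)C)CO | intermediate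
6 | (5S,6R)-5-(iodomethyl)-6,10-dimethyl-1-(trimethylsilyl)undec-9-en-1-yn-6-ol | CC(C)=CCC[C@@](C)(O)[C@H](CCC#C[Si](C)(C)C)CI | intermediate
7 | {[(5S,6R)-5-(iodomethyl)-6,10-dimethyl-1-(trimethylsilyl)undec-9-en-1-yn-6-yl]oxy}trimethylsilane | CC(C)=CCC[C@@](C)(O[Si](C)(C)C)[C@H](CCC#C[Si](C)(C)C)CI | intermediate
8 | (3-bromopropoxy)(tert-butyl)dimethylsilane | CC(C)(C)[Si](C)(C)OCCCBr | starting material
9 | propyne | CC#C | starting material
10 | {3-[(tert-butyldimethylsilyl)oxy]propyl}magnesium bromide | CC(C)(C)[Si](C)(C)OCCC[Mg]Br | intermediate (not isolated)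
11 | {3-[(tert-butyldimethylsilyl)oxy]propyl}copper (MgBr2 complex) | CC(C)(C)[Si](C)(C)OCCC[Cu] | intermediate (not isolated)
12 | {(1Z)-5-[(tert-butyldimethylsilyl)oxy]-2-methylpent-1-en-1-yl}copper | CC(C)(C)[Si](C)(C)OCCC/C(C)=C\[Cu] | intermediate (not isolated)
13 | tert-butyl{[(4Z)-5-iodo-4-methylpent-4-en-1-yl]oxy}dimethylsilane | CC(C)(C)[Si](C)(C)OCCC/C(C)=C\I | intermediate
14 | {(2S,3R)-3,7-dimethyl-3-(trimethylsilyloxy)-2-[4-(trimethylsilyl)but-3-yn-1-yl]oct-6-en-1-yl}zinc iodide | CC(C)=CCC[C@@](C)(O[Si](C)(C)C)[C@H](CCC#C[Si](C)(C)C)C[Zn]I | intermediate (not isolated)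
15 | tert-butyl{[(4Z,7R,8R)-4,8,12-trimethyl-7-[4-(trimethylsilyl)but-3-yn-1-yl]-8-(trimethylsilyloxy)trideca-4,11-dien-1-yl]oxy}dimethylsilane | CC(C)=CCC[C@@](C)(O[Si](C)(C)C)[C@H](CCC#C[Si](C)(C)C)C/C=C(/C)CCCO[Si](C)(C)C(C)(C)C | intermediate
16 | (4Z,7R)-7-[(2R)-2-hydroxy-6-methylhept-5-en-2-yl]-4-methylundec-4-en-10-yn-1-ol | CC(C)=CCC[C@@](C)(O)[C@H](CCC#C)C/C=C(/C)CCCO | intermediate
17 | (E)-alkenyldimethylalane of 16, both hydroxyls as dimethylaluminium alkoxides | CC(C)=CCC[C@@](C)(O[Al](C)C)[C@H](CC/C(C)=C/[Al](C)C)C/C=C(/C)CCCO[Al](C)C | intermediate (not isolated)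
18 | (4Z,7R,10E)-7-[(2R)-2-hydroxy-6-methylhept-5-en-2-yl]-11-iodo-4,10-dimethylundeca-4,10-dien-1-ol | CC(C)=CCC[C@@](C)(O)[C@H](CC/C(C)=C/I)C/C=C(/C)CCCO | intermediate
19 | (4Z,7R,10E)-7-[(2R)-2-hydroxy-6-methylhept-5-en-2-yl]-11-iodo-4,10-dimethylundeca-4,10-dienal | CC(C)=CCC[C@@](C)(O)[C@H](CC/C(C)=C/I)C/C=C(/C)CCC=O | intermediate
20 | tert-butyl 2-(diethoxyphosphoryl)acetate | CCOP(=O)(OCC)CC(=O)OC(C)(C)C | starting material
21 | (2-bromoethoxy)(tert-butyl)dimethylsilane | CC(C)(C)[Si](C)(C)OCCBr | starting material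
22 | sodium salt of the carbanion of 20 | CCOP(=O)(OCC)[CH-]C(=O)OC(C)(C)C.[Na+] | intermediate (not isolated)
23 | tert-butyl 4-[(tert-butyldimethylsilyl)oxy]-2-(diethoxyphosphoryl)butanoate (racemic) | CCOP(=O)(OCC)C(CCO[Si](C)(C)C(C)(C)C)C(=O)OC(C)(C)C | intermediate
24 | bromomagnesium salt of the carbanion of 23 | CCOP(=O)(OCC)[C-](CCO[Si](C)(C)C(C)(C)C)C(=O)OC(C)(C)C.[Mg+2].[Br-] | intermediate (not isolated)
25 | tert-butyl (2E,6Z,9R,12E)-2-{2-[(tert-butyldimethylsilyl)oxy]ethyl}-9-[(2R)-2-hydroxy-6-methylhept-5-en-2-yl]-13-iodo-6,12-dimethyltrideca-2,6,12-trienoate | CC(C)=CCC[C@@](C)(O)[C@H](CC/C(C)=C/I)C/C=C(/C)CC/C=C(/C(=O)OC(C)(C)C)CCO[Si](C)(C)C(C)(C)C | intermediate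
26 | tert-butyl (2E,6Z,9R,12E)-2-(2-hydroxyethyl)-9-[(2R)-2-hydroxy-6-methylhept-5-en-2-yl]-13-iodo-6,12-dimethyltrideca-2,6,12-trienoate | CC(C)=CCC[C@@](C)(O)[C@H](CC/C(C)=C/I)C/C=C(/C)CC/C=C(/C(=O)OC(C)(C)C)CCO | intermediate
27 | tert-butyl (2E,6Z,9R,12E)-9-[(2R)-2-hydroxy-6-methylhept-5-en-2-yl]-13-iodo-2-(2-iodoethyl)-6,12-dimethyltrideca-2,6,12-trienoate | CC(C)=CCC[C@@](C)(O)[C@H](CC/C(C)=C/I)C/C=C(/C)CC/C=C(/C(=O)OC(C)(C)C)CCI | intermediate
28 | tert-butyl (1E,5Z,8R,11E)-8-[(2R)-2-hydroxy-6-methylhept-5-en-2-yl]-5,11-dimethylcyclotetradeca-1,5,11-triene-1-carboxylate | CC(C)=CCC[C@@](C)(O)[C@H]1C/C=C(/C)CC/C=C(/C(=O)OC(C)(C)C)CC/C=C(\C)CC1 | intermediate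
29 | (2R)-2-[(1R,3Z,7E,11E)-8-(hydroxymethyl)-4,12-dimethylcyclotetradeca-3,7,11-trien-1-yl]-6-methylhept-5-en-2-ol | CC(C)=CCC[C@@](C)(O)[C@H]1C/C=C(/C)CC/C=C(/CO)CC/C=C(\C)CC1 | target

**Step count and risks**

Total step count: 15. Longest linear sequence: 13 steps (steps 1–4, 6–9 and 11–15, from nerol).

Steps most likely to fail:

Step 14. Intermolecular radical capture and reductive homocoupling may outrun ring closure, or the alkyl iodide may be lost by hydrodehalogenation or by β-hydride elimination at nickel. The fallback replaces the radical union by a polar one; it sets out from 27 and comes back at 28. Compound 27 would be silylated at the tertiary hydroxyl (Me3SiCl, imidazole, CH2Cl2) to tert-butyl (2E,6Z,9R,12E)-13-iodo-2-(2-iodoethyl)-6,12-dimethyl-9-[(2R)-6-methyl-2-(trimethylsilyloxy)hept-5-en-2-yl]trideca-2,6,12-trienoate F1. Zinc dust with LiCl in THF at 25 °C should insert only into the primary sp3 C–I bond and give the alkylzinc iodide F2. Slow addition of F2 to Pd(PPh3)4 in THF at 60 °C should close the same C10–C11 bond by intramolecular Negishi coupling to the O-trimethylsilyl macrocyclic ester F3. K2CO3 in MeOH would then remove the silyl group and return 28.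

Step 2. The nucleophile may attack the wrong epoxide carbon, or the epoxide may migrate (Payne rearrangement) before it is opened, so that 1,2-diols form. The fallback replaces steric and alkoxide control by electronic control of the opening; it sets out from 2 and comes back at 5. Compound 2 would be oxidised (TEMPO, PhI(OAc)2, MeCN/H2O) to (2R,3R)-3-methyl-3-(4-methylpent-3-en-1-yl)oxirane-2-carboxylic acid F4 and esterified (Me3SiCHN2, MeOH/toluene) to methyl (2R,3R)-3-methyl-3-(4-methylpent-3-en-1-yl)oxirane-2-carboxylate F5. The homocuprate bromomagnesium bis[4-(trimethylsilyl)but-3-yn-1-yl]cuprate F6, prepared from 4 (2 equiv) and CuBr·SMe2 in THF at −40 °C, should attack the α-carbon of the glycidic ester with inversion and give methyl (2S,3R)-3-hydroxy-3,7-dimethyl-2-[4-(trimethylsilyl)but-3-yn-1-yl]oct-6-enoate F7. Reduction with LiAlH4 in Et2O at 0 °C would return 5.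

Step 11. E/Z control may erode through kinetic formation of the Z-enoate from the α-branched phosphonate. The fallback replaces the phosphonate carbanion by a stabilised phosphorane that olefinates under thermodynamic control; it sets out from 19 and comes back at 25. Commercial (tert-butoxycarbonylmethylene)triphenylphosphorane would be C-alkylated with (2-iodoethoxy)(tert-butyl)dimethylsilane (MeCN, reflux) to {1-(tert-butoxycarbonyl)-3-[(tert-butyldimethylsilyl)oxy]propyl}triphenylphosphonium iodide F8. Aqueous NaOH/CH2Cl2 should give tert-butyl 4-[(tert-butyldimethylsilyl)oxy]-2-(triphenylphosphoranylidene)butanoate F9. Wittig reaction of 19 with F9 in toluene at 90 °C should give 25.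

**Further compounds**

F1 | step 14 | tert-butyl (2E,6Z,9R,12E)-13-iodo-2-(2-iodoethyl)-6,12-dimethyl-9-[(2R)-6-methyl-2-(trimethylsilyloxy)hept-5-en-2-yl]trideca-2,6,12-trienoate | CC(C)=CCC[C@@](C)(O[Si](C)(C)C)[C@H](CC/C(C)=C/I)C/C=C(/C)CC/C=C(/C(=O)OC(C)(C)C)CCI
F2 | step 14 | alkylzinc iodide from F1 (zinc at the former CH2I carbon) | CC(C)=CCC[C@@](C)(O[Si](C)(C)C)[C@H](CC/C(C)=C/I)C/C=C(/C)CC/C=C(/C(=O)OC(C)(C)C)CC[Zn]I
F3 | step 14 | tert-butyl (1E,5Z,8R,11E)-5,11-dimethyl-8-[(2R)-6-methyl-2-(trimethylsilyloxy)hept-5-en-2-yl]cyclotetradeca-1,5,11-triene-1-carboxylate | CC(C)=CCC[C@@](C)(O[Si](C)(C)C)[C@H]1C/C=C(/C)CC/C=C(/C(=O)OC(C)(C)C)CC/C=C(\C)CC1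
F4 | step 2 | (2R,3R)-3-methyl-3-(4-methylpent-3-en-1-yl)oxirane-2-carboxylic acid | OC(=O)[C@@H]1O[C@]1(C)CCC=C(C)C
F5 | step 2 | methyl (2R,3R)-3-methyl-3-(4-methylpent-3-en-1-yl)oxirane-2-carboxylate | COC(=O)[C@@H]1O[C@]1(C)CCC=C(C)C
F6 | step 2 | bromomagnesium bis[4-(trimethylsilyl)but-3-yn-1-yl]cuprate | C[Si](C)(C)C#CCC[Cu-]CCC#C[Si](C)(C)C.[Mg+2].[Br-]
F7 | step 2 | methyl (2S,3R)-3-hydroxy-3,7-dimethyl-2-[4-(trimethylsilyl)but-3-yn-1-yl]oct-6-enoate | CC(C)=CCC[C@@](C)(O)[C@H](CCC#C[Si](C)(C)C)C(=O)OC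
F8 | step 11 | {1-(tert-butoxycarbonyl)-3-[(tert-butyldimethylsilyl)oxy]propyl}triphenylphosphonium iodide | CC(C)(C)OC(=O)C(CCO[Si](C)(C)C(C)(C)C)[P+](c1ccccc1)(c1ccccc1)c1ccccc1.[I-]
F9 | step 11 | tert-butyl 4-[(tert-butyldimethylsilyl)oxy]-2-(triphenylphosphoranylidene)butanoate | CC(C)(C)OC(=O)C(CCO[Si](C)(C)C(C)(C)C)=P(c1ccccc1)(c1ccccc1)c1ccccc1
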